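Ring A is disconnected so that C5–C8, with the C6 and C7 methoxy groups, come from dimethyl squarate, while the C4a=C8a bond is recognised as the C3=C2 enol-ether double bond of a preformed 2-aryl-4-pyranone. Heating a 4-hydroxy-4-(pyranon-2-yl)-2,3-dimethoxycyclobutenone opens the four-membered ring to a ketene that closes onto pyranone C3, forging C4a–C5 and delivering the whole flavone as its 5,8-hydroquinone in one operation. The step exploits the contiguous oxygenation of ring A at C5, C6 and C7 and the peri relationship of C5–OH to the C4 carbonyl, which lets the surplus C8–OH be excised selectively.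

Key step: step 5

Remark: the tertiary hydroxyl of 11 is deliberately left unprotected. It is the donor that steers the ring opening, and it emerges as the free C8 phenol needed for the deoxygenation, so protection would only add steps. The hydroquinone 14 is therefore handled under argon.

Assumption: 1, 5, 9 and TMPMgCl·LiCl (THF solution) are purchased.

Step 1
Reactants: 1 1,2,3,4-tetramethoxybenzene
Product: 3 2,3,4,5-tetramethoxybenzoic acid, via aryllithium 2 (not isolated)
Conditions: n-BuLi, TMEDA, THF, 0 °C; CO2, −78 °C to rt; aq HCl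
Reagents that add atoms: carbon dioxide, O=C=O
Why: Directed ortho-metalation, in which a flanking methoxy group guides n-BuLi/TMEDA to one of the two equivalent ring hydrogens of 1, followed by carboxylation of aryllithium 2 and acidification, should give 3 as the only possible regioisomer.

Step 2
Reactants: 3 2,3,4,5-tetramethoxybenzoic acid
Product: 4 2,3,4,5-tetramethoxybenzoyl chloride
Conditions: (COCl)2, cat. DMF, CH2Cl2, 0 °C to rt; evaporate, use crude
Reagents that add atoms: oxalyl chloride, O=C(Cl)C(=O)Cl
Why: DMF-catalysed (Vilsmeier-type) conversion of a carboxylic acid into its chloride with oxalyl chloride is tolerated by aryl methyl ethers and leaves only volatile by-products.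

Step 3
Reactants: 4 2,3,4,5-tetramethoxybenzoyl chloride; 5 (E)-4-methoxybut-3-en-2-one
Product: 8 2-(2,3,4,5-tetramethoxyphenyl)-4H-pyran-4-one, via lithium dienolate 6 (not isolated), via diketone 7 (not isolated)
Conditions: 5 (2.2 equiv), LiN(SiMe3)2 (2.2 equiv), THF, −78 °C; 4 (1 equiv), −78 °C; then TFA (excess), THF/CH2Cl2, −78 °C to rt
Reagents that add atoms: none
Why: Acylative γ-pyrone synthesis, in which the kinetic lithium dienolate 6 is C-acylated by the aroyl chloride (the second equivalent of 6 absorbing the acidic proton of diketone 7) and acid then closes the enol oxygen onto the methoxyvinyl ketone by 6-endo oxa-Michael addition and loss of methanol, should give the pyranone directly at the correct oxidation level.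

Step 4
Reactants: 8 2-(2,3,4,5-tetramethoxyphenyl)-4H-pyran-4-one; 9 dimethyl squarate (3,4-dimethoxycyclobut-3-ene-1,2-dione)
Product: 11 racemic 4-hydroxy-2,3-dimethoxy-4-[4-oxo-6-(2,3,4,5-tetramethoxyphenyl)-4H-pyran-2-yl]cyclobut-2-en-1-one, via pyranonylmagnesium chloride 10 (not isolated)
Conditions: TMPMgCl·LiCl (1.15 equiv), THF, −40 °C; cannula into 9 (1.5 equiv), THF, −78 °C; aq NH4Cl, −78 °C to rt
Reagents that add atoms: none
Why: Deprotonative magnesiation with the hindered amide base should remove C6–H, the only sp2 hydrogen next to the ring oxygen and the most acidic site of a 4-pyranone (as C2–H in chromones), and the Grignard reagent 10 then undergoes 1,2-addition to one of the two equivalent squarate carbonyls, the new carbinol centre forming as a racemate that is erased in step 5.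

Step 5
Reactants: 11 racemic 4-hydroxy-2,3-dimethoxy-4-[4-oxo-6-(2,3,4,5-tetramethoxyphenyl)-4H-pyran-2-yl]cyclobut-2-en-1-one
Product: 14 5,8-dihydroxy-6,7-dimethoxy-2-(2,3,4,5-tetramethoxyphenyl)-4H-chromen-4-one, via dienylketene 12 (not isolated), via cyclohexadienone 13 (not isolated)
Conditions: degassed toluene (0.02 M), 110 °C, Ar (p-xylene, 138 °C, if conversion is slow)
Reagents that add atoms: none
Why: Heat opens the cyclobutenone by a four-electron conrotatory cleavage of the C1–C4 bond in which the hydroxyl, as the better donor, rotates outward, so that dienylketene 12 carries the pyranone cis to the ketene. A six-electron disrotatory electrocyclization of the ketene C=C, the central C=C and the pyranone C2=C3 bond then joins the ketene carbon to pyranone C3 (the future C4a–C5 bond), and the doubly carbonyl-activated C4a–H of 13 should tautomerise at once to the aromatic hydroquinone 14. The closest known reaction type is the thermal ring expansion of 4-aryl-, 4-heteroaryl- and 4-alkenyl-4-hydroxycyclobutenones to hydroquinones (Moore rearrangement), applied here to a pyranone whose C2=C3 bond behaves as an enol-ether alkene. Ring A closes in a pericyclic six-electron mode with all six ring carbons lying in the triene, not by a polar exo or endo cyclization. No stereocentre is created in 14, since the carbinol centre of racemic 11 and the transient C4a centre of 13 both become sp2. The selectivity needed is closure at C3 and nowhere else, which is secured because C3 is the only carbon flanking the point of attachment (the other neighbour is the ring oxygen) and its nucleophilic enol-ether β-carbon character matches the electrophilic ketene carbon; the step is an isomerisation and releases no by-product.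

Step 6
Reactants: 14 5,8-dihydroxy-6,7-dimethoxy-2-(2,3,4,5-tetramethoxyphenyl)-4H-chromen-4-one
Product: 15 5-hydroxy-6,7-dimethoxy-4-oxo-2-(2,3,4,5-tetramethoxyphenyl)-4H-chromen-8-yl trifluoromethanesulfonate
Conditions: PhNTf2 (1.05 equiv), Et3N (1.5 equiv), DMAP (5 mol %), degassed CH2Cl2, 0 °C to rt, Ar
Reagents that add atoms: N-phenylbis(trifluoromethanesulfonimide), O=S(=O)(N(c1ccccc1)S(=O)(=O)C(F)(F)F)C(F)(F)F
Why: Chemoselective O-sulfonylation should occur only at the free C8 phenol, because the C5 hydroxyl is locked in a six-membered hydrogen bond to the C4 carbonyl and is far less nucleophilic, as in the known selective sulfonylation of the non-chelated hydroxyl of 5,7-dihydroxyflavones.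

Step 7
Reactants: 15 5-hydroxy-6,7-dimethoxy-4-oxo-2-(2,3,4,5-tetramethoxyphenyl)-4H-chromen-8-yl trifluoromethanesulfonate
Product: 16 5-hydroxy-6,7-dimethoxy-2-(2,3,4,5-tetramethoxyphenyl)-4H-chromen-4-one
Conditions: Pd(OAc)2 (5 mol %), dppf (6 mol %), HCO2H (3 equiv), Et3N (4 equiv), DMF, 70 °C
Reagents that add atoms: none
Why: Palladium-catalysed formate reduction of an aryl triflate, in which zerovalent palladium formed in situ from Pd(OAc)2 inserts into the C8–O bond, formate replaces triflate and decarboxylates to a hydride, and reductive elimination gives C8–H, should leave the chelated phenol, the chromone and the methyl ethers untouched.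

Step 8
Reactants: 16 5-hydroxy-6,7-dimethoxy-2-(2,3,4,5-tetramethoxyphenyl)-4H-chromen-4-one
Product: 17 agehoustin B, 5,6,7-trimethoxy-2-(2,3,4,5-tetramethoxyphenyl)-4H-chromen-4-one
Conditions: MeI (5 equiv), K2CO3 (3 equiv), acetone, reflux
Reagents that add atoms: iodomethane, CI
Why: Williamson O-methylation of the hydrogen-bonded C5 phenol is slow but is the only alkylation possible, so excess MeI and K2CO3 in refluxing acetone should drive it to the heptamethyl ether.

Compound list
1 | 1,2,3,4-tetramethoxybenzene | COc1ccc(OC)c(OC)c1OC | starting material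
2 | (2,3,4,5-tetramethoxyphenyl)lithium | [Li]c1cc(OC)c(OC)c(OC)c1OC | intermediate
3 | 2,3,4,5-tetramethoxybenzoic acid | COc1cc(C(=O)O)c(OC)c(OC)c1OC | intermediate
4 | 2,3,4,5-tetramethoxybenzoyl chloride | COc1cc(C(=O)Cl)c(OC)c(OC)c1OC | intermediate
5 | (E)-4-methoxybut-3-en-2-one | CO/C=C/C(C)=O | starting material
6 | lithium (E)-4-methoxybuta-1,3-dien-2-olate | CO/C=C/C(=C)O[Li] | intermediate
7 | (E)-5-methoxy-1-(2,3,4,5-tetramethoxyphenyl)pent-4-ene-1,3-dione (largely enolised) | COc1cc(C(=O)CC(=O)/C=C/OC)c(OC)c(OC)c1OC | intermediate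
8 | 2-(2,3,4,5-tetramethoxyphenyl)-4H-pyran-4-one | COc1cc(-c2cc(=O)cco2)c(OC)c(OC)c1OC | intermediate
9 | dimethyl squarate (3,4-dimethoxycyclobut-3-ene-1,2-dione) | COc1c(OC)c(=O)c1=O | starting material
10 | chloro[4-oxo-6-(2,3,4,5-tetramethoxyphenyl)-4H-pyran-2-yl]magnesium (LiCl complex) | COc1cc(-c2cc(=O)cc([Mg]Cl)o2)c(OC)c(OC)c1OC | intermediate
11 | racemic 4-hydroxy-2,3-dimethoxy-4-[4-oxo-6-(2,3,4,5-tetramethoxyphenyl)-4H-pyran-2-yl]cyclobut-2-en-1-one | COC1=C(OC)C(O)(c2cc(=O)cc(-c3cc(OC)c(OC)c(OC)c3OC)o2)C1=O | intermediate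
12 | (3Z)-4-hydroxy-2,3-dimethoxy-4-[4-oxo-6-(2,3,4,5-tetramethoxyphenyl)-4H-pyran-2-yl]buta-1,3-dien-1-one | O=C=C(OC)/C(OC)=C(/O)c1cc(=O)cc(-c2cc(OC)c(OC)c(OC)c2OC)o1 | intermediate
13 | racemic 8-hydroxy-6,7-dimethoxy-2-(2,3,4,5-tetramethoxyphenyl)-4aH-chromene-4,5-dione | COC1=C(OC)C(=O)C2C(=O)C=C(c3cc(OC)c(OC)c(OC)c3OC)OC2=C1O | intermediate
14 | 5,8-dihydroxy-6,7-dimethoxy-2-(2,3,4,5-tetramethoxyphenyl)-4H-chromen-4-one | COc1cc(-c2cc(=O)c3c(O)c(OC)c(OC)c(O)c3o2)c(OC)c(OC)c1OC | intermediate
15 | 5-hydroxy-6,7-dimethoxy-4-oxo-2-(2,3,4,5-tetramethoxyphenyl)-4H-chromen-8-yl trifluoromethanesulfonate | COc1cc(-c2cc(=O)c3c(O)c(OC)c(OC)c(OS(=O)(=O)C(F)(F)F)c3o2)c(OC)c(OC)c1OC | intermediate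
16 | 5-hydroxy-6,7-dimethoxy-2-(2,3,4,5-tetramethoxyphenyl)-4H-chromen-4-one | COc1cc(-c2cc(=O)c3c(O)c(OC)c(OC)cc3o2)c(OC)c(OC)c1OC | intermediate
17 | agehoustin B, 5,6,7-trimethoxy-2-(2,3,4,5-tetramethoxyphenyl)-4H-chromen-4-one | COc1cc(-c2cc(=O)c3c(OC)c(OC)c(OC)cc3o2)c(OC)c(OC)c1OC | target

Total step count: 8. Longest linear sequence: 8 steps (1 to 17).

Steps most likely to fail

Step 5. The ring opening itself is not in doubt, but the six-electron closure onto the electron-poor pyranone may be slow. The ketene could then be lost by oligomerisation or by capture of adventitious water, and the hydroquinone could be oxidised during prolonged heating. The fallback abandons the squarate annulation and buys ring A instead; it sets out from acid chloride 4 and comes back to the route at target 17. Compound 4 acylates commercial 1-(6-hydroxy-2,3,4-trimethoxyphenyl)ethan-1-one (CC(=O)c1c(O)cc(OC)c(OC)c1OC; pyridine, DMAP, CH2Cl2) to give 2-acetyl-3,4,5-trimethoxyphenyl 2,3,4,5-tetramethoxybenzoate F1. KOH in pyridine at 50 °C effects the Baker–Venkataraman acyl shift to 1-(6-hydroxy-2,3,4-trimethoxyphenyl)-3-(2,3,4,5-tetramethoxyphenyl)propane-1,3-dione F2. Catalytic H2SO4 in AcOH at 90 °C then closes F2 to 17 by cyclodehydration.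

Step 4. Deprotonation at −40 °C may be slower than conjugate addition of the magnesiated pyranone to pyranone not yet metalated, so that self-condensation and incomplete metalation erode the addition to the squarate. The fallback separates C–H activation from C–C bond formation; it sets out from pyranone 8 and comes back to the route at Grignard reagent 10 and thence 11. TMPZnCl·LiCl in THF at 25 °C should give the non-nucleophilic chloro[4-oxo-6-(2,3,4,5-tetramethoxyphenyl)-4H-pyran-2-yl]zinc F3, which is quenched with I2 to 2-iodo-6-(2,3,4,5-tetramethoxyphenyl)-4H-pyran-4-one F4. Iodine–magnesium exchange of F4 with i-PrMgCl·LiCl at −78 °C then generates 10 rapidly and completely in the absence of amide base and of free pyranone, and 10 is added to 9 as in the main route.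

Step 6. Under base the hydroquinone may be oxidised to the 5,8-quinone, or sulfonylation may spill over to the chelated C5 hydroxyl. The fallback differentiates the two oxygens before ring A exists; it sets out from cyclobutenone 11 and comes back to the route at triflate 15. Et3SiOTf and 2,6-lutidine in CH2Cl2 at −78 °C convert 11 into racemic 2,3-dimethoxy-4-[4-oxo-6-(2,3,4,5-tetramethoxyphenyl)-4H-pyran-2-yl]-4-(triethylsilyloxy)cyclobut-2-en-1-one F5. Thermolysis in toluene at 110 °C, the established ring expansion of 4-silyloxycyclobutenones, should proceed through (3Z)-2,3-dimethoxy-4-[4-oxo-6-(2,3,4,5-tetramethoxyphenyl)-4H-pyran-2-yl]-4-(triethylsilyloxy)buta-1,3-dien-1-one F6 and racemic 6,7-dimethoxy-2-(2,3,4,5-tetramethoxyphenyl)-8-(triethylsilyloxy)-4aH-chromene-4,5-dione F7 to the air-stable 5-hydroxy-6,7-dimethoxy-2-(2,3,4,5-tetramethoxyphenyl)-8-(triethylsilyloxy)-4H-chromen-4-one F8. CsF and PhNTf2 in MeCN at rt then unmask only the C8 phenoxide and trap it as 15.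

Further compounds
F1 | step 5 | 2-acetyl-3,4,5-trimethoxyphenyl 2,3,4,5-tetramethoxybenzoate | CC(=O)c1c(OC(=O)c2cc(OC)c(OC)c(OC)c2OC)cc(OC)c(OC)c1OC
F2 | step 5 | 1-(6-hydroxy-2,3,4-trimethoxyphenyl)-3-(2,3,4,5-tetramethoxyphenyl)propane-1,3-dione | COc1cc(C(=O)CC(=O)c2c(O)cc(OC)c(OC)c2OC)c(OC)c(OC)c1OC
F3 | step 4 | chloro[4-oxo-6-(2,3,4,5-tetramethoxyphenyl)-4H-pyran-2-yl]zinc (LiCl complex) | COc1cc(-c2cc(=O)cc([Zn]Cl)o2)c(OC)c(OC)c1OC
F4 | step 4 | 2-iodo-6-(2,3,4,5-tetramethoxyphenyl)-4H-pyran-4-one | COc1cc(-c2cc(=O)cc(I)o2)c(OC)c(OC)c1OC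
F5 | step 6 | racemic 2,3-dimethoxy-4-[4-oxo-6-(2,3,4,5-tetramethoxyphenyl)-4H-pyran-2-yl]-4-(triethylsilyloxy)cyclobut-2-en-1-one | COC1=C(OC)C(O[Si](CC)(CC)CC)(c2cc(=O)cc(-c3cc(OC)c(OC)c(OC)c3OC)o2)C1=O
F6 | step 6 | (3Z)-2,3-dimethoxy-4-[4-oxo-6-(2,3,4,5-tetramethoxyphenyl)-4H-pyran-2-yl]-4-(triethylsilyloxy)buta-1,3-dien-1-one | O=C=C(OC)/C(OC)=C(/O[Si](CC)(CC)CC)c1cc(=O)cc(-c2cc(OC)c(OC)c(OC)c2OC)o1
F7 | step 6 | racemic 6,7-dimethoxy-2-(2,3,4,5-tetramethoxyphenyl)-8-(triethylsilyloxy)-4aH-chromene-4,5-dione | COC1=C(OC)C(=O)C2C(=O)C=C(c3cc(OC)c(OC)c(OC)c3OC)OC2=C1O[Si](CC)(CC)CC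
F8 | step 6 | 5-hydroxy-6,7-dimethoxy-2-(2,3,4,5-tetramethoxyphenyl)-8-(triethylsilyloxy)-4H-chromen-4-one | COc1cc(-c2cc(=O)c3c(O)c(OC)c(OC)c(O[Si](CC)(CC)CC)c3o2)c(OC)c(OC)c1OC
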